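**Plan**

- Retrosynthesis: the three ester groups are cleaved last. The C2–O and C5–O bonds are then cut together as the O–O bond of an endoperoxide (singlet oxygen). The C1–C6 bond shared by the oxirane and the cyclohexene is cut next, which turns the arene oxide into an oxepin. The heptenyl C=C goes back to a formyl group, and the oxepin goes back through an oxaquadricyclane and a 7-oxanorbornadiene to a 2-substituted furan and an acetylenic aldehyde.
- Enabling feature: in the 7-oxabicyclo[4.1.0]hept-3-ene core the hydroxyls at C2 and C5 are cis to each other and trans to O7, and O7 bridges C1 and C6. That is the reduced singlet-oxygen adduct of an arene oxide, whose valence tautomer is an oxepin lacking only the C1–C6 bond.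
- Forward: Stille coupling puts the side chain on furan; a Diels–Alder reaction builds the oxygen-bridged bicycle; photochemical [2+2] and thermal opening give the seven-membered oxepin; olefination adds the heptenyl group. A 6π closure then forms the six- and three-membered rings at once and singlet oxygen traps the diene; reduction, resolution and saponification finish.
- Helpers: the formyl group activates the alkyne and the photochemical step and then becomes C1 of the heptenyl chain. The benzoate masks CH2OH, the peroxide bridge is a temporary ring, and the acetate is the resolution handle; all acyl groups leave in the last step.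
- Stereochemistry: the relative configuration at C1, C2, C5 and C6 comes from the key step (cis ring fusion, singlet oxygen anti to the epoxide). The absolute configuration comes from a lipase kinetic resolution. The two E double bonds come from bromide 2 and the Julia–Kocienski step.

Key step: step 10

Assumption: in step 12 the lipase is taken to follow the usual size rule for secondary alcohols at C5 (alkene carbon C4 large, epoxide carbon C6 medium), so the (5S)-alcohol of the target series is the one acylated; with the opposite preference the unreacted diol would enter step 13 and nothing else would change.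

**Route**

Step 1
Reactants: 1 2-(tributylstannyl)furan; 2 methyl (E)-4-bromo-2-methylbut-2-enoate
Product: 3 methyl (E)-4-(furan-2-yl)-2-methylbut-2-enoate
Conditions: Pd2(dba)3 (cat.), tri(2-furyl)phosphine, THF, 50 °C
Reagents that add atoms: none
Why: Stille coupling of a 2-furylstannane with an allylic bromide through a π-allyl palladium intermediate should join the furan to the unsubstituted allyl terminus and keep the more stable E enoate.

Step 2
Reactants: 4 but-2-yne-1,4-diol (3 equiv)
Product: 5 4-hydroxybut-2-yn-1-yl benzoate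
Conditions: BzCl (1 equiv), pyridine, CH2Cl2, 0 °C
Reagents that add atoms: benzoyl chloride O=C(Cl)c1ccccc1
Why: Monoacylation of a symmetrical diol used in excess; the benzoate is transparent above 300 nm and leaves in the last step together with the other esters.

Step 3
Reactants: 5 4-hydroxybut-2-yn-1-yl benzoate
Product: 6 4-oxobut-2-yn-1-yl benzoate
Conditions: MnO2 (activated, excess), CH2Cl2, rt
Reagents that add atoms: none
Why: Oxidation of a propargylic alcohol to the ynal with activated MnO2 should leave the benzoate and the triple bond untouched.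

Step 4
Reactants: 3 methyl (E)-4-(furan-2-yl)-2-methylbut-2-enoate; 6 4-oxobut-2-yn-1-yl benzoate
Product: 7 methyl (E)-4-[3-(benzoyloxymethyl)-2-formyl-7-oxabicyclo[2.2.1]hepta-2,5-dien-1-yl]-2-methylbut-2-enoate (racemic)
Conditions: neat, BHT (trace), 50 °C, dark
Reagents that add atoms: none
Why: Diels–Alder reaction of a 2-alkylfuran with an acetylenic aldehyde, in which the "ortho" rule (largest HOMO coefficient at the free C5 of the furan, largest LUMO coefficient at the alkyne carbon β to the formyl group) should join the formyl-bearing carbon to the substituted furan carbon and so fix the later 2,4,5-pattern of the oxepin; no stereocentre of the target is set here.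

Step 5
Reactants: 7 the 7-oxanorbornadiene aldehyde
Product: 8 methyl (E)-4-[5-(benzoyloxymethyl)-1-formyl-3-oxatetracyclo[3.2.0.0(2,7).0(4,6)]hept-2-yl]-2-methylbut-2-enoate (racemic)
Conditions: hν (350 nm), degassed MeCN, 0 °C
Reagents that add atoms: none
Why: Intramolecular [2+2] photocycloaddition of the two ring double bonds (norbornadiene–quadricyclane photoisomerisation in the 7-oxa series), driven through the n,π* band of the enal so that the enoate and benzoate chromophores stay dark.

Step 6
Reactants: 8 the 3-oxaquadricyclane aldehyde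
Product: 9 methyl (E)-4-[5-(benzoyloxymethyl)-4-formyloxepin-2-yl]-2-methylbut-2-enoate
Conditions: toluene, 90 °C, base-washed glass, dark
Reagents that add atoms: none
Why: Thermal oxaquadricyclane–oxepin rearrangement, in which the cyclopropane bonds from the two oxygen-bearing carbons to the formyl- and benzoyloxymethyl-bearing carbons break (C2–C1 is a donor–acceptor bond) and the resulting cyclobutene opens, which should place the former alkyne carbons at C4 and C5 of the oxepin.

Step 7
Reactants: 10 1-phenyl-1H-tetrazole-5-thiol; 11 1-bromohexane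
Product: 12 5-(hexylsulfanyl)-1-phenyl-1H-tetrazole
Conditions: K2CO3, acetone, reflux
Reagents that add atoms: none
Why: S-Alkylation of the thiolate by SN2 displacement at a primary bromide.

Step 8
Reactants: 12 5-(hexylsulfanyl)-1-phenyl-1H-tetrazole
Product: 13 5-(hexylsulfonyl)-1-phenyl-1H-tetrazole
Conditions: H2O2 (30% aq.), (NH4)6Mo7O24·4H2O (cat.), EtOH, rt
Reagents that add atoms: hydrogen peroxide OO
Why: Molybdate-catalysed oxidation of the sulfide to the sulfone, the standard access to Julia–Kocienski reagents.

Step 9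
Reactants: 9 the oxepin aldehyde; 13 5-(hexylsulfonyl)-1-phenyl-1H-tetrazole
Product: 14 methyl (E)-4-[5-(benzoyloxymethyl)-4-[(E)-hept-1-enyl]oxepin-2-yl]-2-methylbut-2-enoate
Conditions: 13, KN(SiMe3)2, DME, −78 °C; then 9, −78 to −20 °C
Reagents that add atoms: none
Why: Julia–Kocienski olefination (addition, Smiles rearrangement, loss of SO2 and tetrazololate) should give mainly the E alkene with a potassium counter-ion in DME, and the sulfone is metalated before the aldehyde is added so that the doubly allylic CH2 of the side chain is not deprotonated by the amide base.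

Step 10
Reactants: 14 the heptenyl oxepin
Product: 16 methyl (E)-4-[9-(benzoyloxymethyl)-8-[(E)-hept-1-enyl]-3,6,7-trioxatricyclo[3.2.2.0(2,4)]non-8-en-2-yl]-2-methylbut-2-enoate (racemic; peroxide bridge on the face opposite to the epoxide oxygen), via arene oxide 15 (not isolated)
Conditions: O2, methylene blue (cat.), hν (660 nm LED), CH2Cl2, −78 °C
Reagents that add atoms: dioxygen O=O
Why: Oxepin 14 is in fast equilibrium with its valence tautomer 15 through a thermal disrotatory 6π electrocyclisation that joins the two oxygen-bearing carbons C2 and C7 of the oxepin (the future C1 and C6), and 15 is drained from the equilibrium by suprafacial [4+2] cycloaddition of singlet oxygen to its cyclohexa-1,3-diene. The closest known reaction type is the photooxygenation of the parent oxepin–benzene oxide system, and of arene oxides substituted at an epoxide carbon, to anti endoperoxides. The single new C–C bond closes two rings, the cyclohexadiene (6π electrocyclic, disrotatory, hence cis-fused) and the oxirane (same bond, the oxygen bridge being already in place), and the 1,2-dioxane ring is closed by the concerted [4+2] addition. C1 and C6 are set together by the geometry of the electrocyclisation, and C2 and C5 by attack of singlet oxygen on the diene face opposite to the epoxide oxygen (steric shielding and lone-pair repulsion), so both new C–O bonds should be cis to each other and trans to the epoxide as in the target; the product is racemic because 14 is achiral. The step needs site selectivity for the ring diene over the diene that includes the heptenyl double bond: in 14 that diene cannot become s-cis because the benzoyloxymethyl group on C5 sits inside, and in 15 the s-cis-locked homoannular diene should react faster than the semicyclic one. Red light absorbed only by the sensitiser and the low temperature should keep 14 from photoisomerising and 16 from rearranging to a bis-epoxide.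

Step 11
Reactants: 16 the epoxy endoperoxide
Product: 17 methyl (E)-4-[(1S*,2R*,5S*,6R*)-4-(benzoyloxymethyl)-3-[(E)-hept-1-enyl]-2,5-dihydroxy-7-oxabicyclo[4.1.0]hept-3-en-1-yl]-2-methylbut-2-enoate (racemic)
Conditions: thiourea, wet MeOH, 0 °C to rt
Reagents that add atoms: none
Why: Thiourea reduction of the O–O bond of a bicyclic endoperoxide leaves both C–O bonds intact and should therefore deliver the cis-2,5-diol trans to the epoxide without touching the epoxide, the esters or the alkenes.

Step 12
Reactants: 17 the racemic epoxy diol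
Product: 18 methyl (E)-4-[(1S,2R,5S,6R)-5-acetoxy-4-(benzoyloxymethyl)-3-[(E)-hept-1-enyl]-2-hydroxy-7-oxabicyclo[4.1.0]hept-3-en-1-yl]-2-methylbut-2-enoate
Conditions: lipase from Burkholderia cepacia (immobilised), vinyl acetate, MTBE, 30 °C, stopped near half conversion
Reagents that add atoms: vinyl acetate C=COC(C)=O
Why: Lipase-catalysed kinetic resolution by enantioselective transesterification, in which the less hindered C5 hydroxyl of the (1S,2R,5S,6R) enantiomer should be acylated while the (1R,2S,5R,6S)-diol stays unchanged and is removed by chromatography, which fixes the absolute configuration of all four stereocentres.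

Step 13
Reactants: 18 the resolved acetate
Product: 19 (E)-4-[(1S,2R,5S,6R)-3-[(E)-hept-1-enyl]-2,5-dihydroxy-4-(hydroxymethyl)-7-oxabicyclo[4.1.0]hept-3-en-1-yl]-2-methylbut-2-enoic acid (target)
Conditions: LiOH·H2O, THF/MeOH/H2O, 0 °C; then 1 M HCl to pH 4, 0 °C
Reagents that add atoms: lithium hydroxide [Li+].[OH-]
Why: One saponification should cleave the methyl ester, the acetate and the benzoate at a temperature low enough that Payne rearrangement of the trans epoxy alcohols does not compete, and no stereocentre is epimerisable under these conditions.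

**Compound list**

1 | 2-(tributylstannyl)furan | CCCC[Sn](CCCC)(CCCC)c1ccco1 | starting material
2 | methyl (E)-4-bromo-2-methylbut-2-enoate | COC(=O)/C(C)=C/CBr | starting material
3 | methyl (E)-4-(furan-2-yl)-2-methylbut-2-enoate | COC(=O)/C(C)=C/Cc1ccco1 | intermediate
4 | but-2-yne-1,4-diol | OCC#CCO | starting material
5 | 4-hydroxybut-2-yn-1-yl benzoate | OCC#CCOC(=O)c1ccccc1 | intermediate
6 | 4-oxobut-2-yn-1-yl benzoate | O=CC#CCOC(=O)c1ccccc1 | intermediate
7 | methyl (E)-4-[3-(benzoyloxymethyl)-2-formyl-7-oxabicyclo[2.2.1]hepta-2,5-dien-1-yl]-2-methylbut-2-enoate (racemic) | O=CC1=C(COC(=O)c2ccccc2)C2C=CC1(C/C=C(\C)C(=O)OC)O2 | intermediate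
8 | methyl (E)-4-[5-(benzoyloxymethyl)-1-formyl-3-oxatetracyclo[3.2.0.0(2,7).0(4,6)]hept-2-yl]-2-methylbut-2-enoate (racemic) | O=CC12C3(COC(=O)c4ccccc4)C4OC1(C/C=C(\C)C(=O)OC)C2C34 | intermediate
9 | methyl (E)-4-[5-(benzoyloxymethyl)-4-formyloxepin-2-yl]-2-methylbut-2-enoate | O=CC1=C(COC(=O)c2ccccc2)C=COC(C/C=C(\C)C(=O)OC)=C1 | intermediate
10 | 1-phenyl-1H-tetrazole-5-thiol | Sc1nnnn1-c1ccccc1 | starting material
11 | 1-bromohexane | CCCCCCBr | starting material
12 | 5-(hexylsulfanyl)-1-phenyl-1H-tetrazole | CCCCCCSc1nnnn1-c1ccccc1 | intermediate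
13 | 5-(hexylsulfonyl)-1-phenyl-1H-tetrazole | CCCCCCS(=O)(=O)c1nnnn1-c1ccccc1 | intermediate
14 | methyl (E)-4-[5-(benzoyloxymethyl)-4-[(E)-hept-1-enyl]oxepin-2-yl]-2-methylbut-2-enoate | CCCCC/C=C/C1=C(COC(=O)c2ccccc2)C=COC(C/C=C(\C)C(=O)OC)=C1 | intermediate
15 | methyl (E)-4-[4-(benzoyloxymethyl)-3-[(E)-hept-1-enyl]-7-oxabicyclo[4.1.0]hepta-2,4-dien-1-yl]-2-methylbut-2-enoate (arene oxide, cis-fused, racemic, valence tautomer of 14) | CCCCC/C=C/C1=CC2(C/C=C(\C)C(=O)OC)OC2C=C1COC(=O)c1ccccc1 | intermediate (not isolated)
16 | methyl (E)-4-[9-(benzoyloxymethyl)-8-[(E)-hept-1-enyl]-3,6,7-trioxatricyclo[3.2.2.0(2,4)]non-8-en-2-yl]-2-methylbut-2-enoate (racemic, peroxide bridge anti to the epoxide oxygen; enantiomer of the target series drawn) | CCCCC/C=C/C1=C(COC(=O)c2ccccc2)[C@@H]2OO[C@H]1[C@]3(C/C=C(\C)C(=O)OC)O[C@H]23 | intermediate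
17 | methyl (E)-4-[(1S*,2R*,5S*,6R*)-4-(benzoyloxymethyl)-3-[(E)-hept-1-enyl]-2,5-dihydroxy-7-oxabicyclo[4.1.0]hept-3-en-1-yl]-2-methylbut-2-enoate (racemic; enantiomer of the target series drawn) | CCCCC/C=C/C1=C(COC(=O)c2ccccc2)[C@H](O)[C@H]2O[C@@]2(C/C=C(\C)C(=O)OC)[C@@H]1O | intermediate
18 | methyl (E)-4-[(1S,2R,5S,6R)-5-acetoxy-4-(benzoyloxymethyl)-3-[(E)-hept-1-enyl]-2-hydroxy-7-oxabicyclo[4.1.0]hept-3-en-1-yl]-2-methylbut-2-enoate | CCCCC/C=C/C1=C(COC(=O)c2ccccc2)[C@H](OC(C)=O)[C@H]2O[C@@]2(C/C=C(\C)C(=O)OC)[C@@H]1O | intermediate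
19 | (E)-4-[(1S,2R,5S,6R)-3-[(E)-hept-1-enyl]-2,5-dihydroxy-4-(hydroxymethyl)-7-oxabicyclo[4.1.0]hept-3-en-1-yl]-2-methylbut-2-enoic acid | CCCCC/C=C/C1=C(CO)[C@H](O)[C@H]2O[C@@]2(C/C=C(\C)C(=O)O)[C@@H]1O | target

**Step count and risks**

Total step count: 13. Longest linear sequence: 10 steps (steps 2 to 6 and 9 to 13, from but-2-yne-1,4-diol).

Steps most likely to fail:

Step 10. What may go wrong is loss of site selectivity: singlet oxygen may add across the semicyclic diene formed by C2=C3 of 15 and the heptenyl double bond, or oxidise the electron-rich polyene by an ene pathway. The fallback moves the photooxygenation in front of the olefination, so that no second diene is present. It sets out from 9. Photooxygenation under the conditions of step 10 should give the formyl endoperoxide F1, and thiourea reduction the diol aldehyde F2. Et3SiOTf with 2,6-lutidine should give the bis(triethylsilyl) ether F3, and Julia–Kocienski olefination with 13 the heptenyl bis(silyl ether) F4. HF·pyridine in THF then removes both silyl groups and the sequence comes back to the route at 17.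

Step 4. What may go wrong is a cycloaddition too slow for a singly activated ynal, so that polymerisation of 6 or cycloreversion takes over, or a weak "ortho" preference. The fallback uses the more electron-poor, commercial dienophile 4,4-diethoxybut-2-ynal (CCOC(OCC)C#CC=O) and turns its acetal into the benzoyloxymethyl group only after the ring system stands. It sets out from 3. The Diels–Alder reaction should give the acetal adduct F5. The conditions of steps 5, 6, 9, 10 and 11 should then give in turn the oxaquadricyclane F6, the oxepin aldehyde F7, the heptenyl oxepin F8, the endoperoxide F9 and the diol acetal F10. PPTS in wet acetone should free the dienal F11, and NaBH4 with CeCl3·7H2O should reduce it to the triol F12. Benzoyl chloride with 2,4,6-collidine at −78 °C acylates only the primary hydroxyl, and the sequence comes back to the route at 17.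

Step 12. What may go wrong is low enantioselectivity of the enzyme or acylation at the C2 hydroxyl. The fallback is a classical resolution through diastereomeric esters. It sets out from 17. (S)-2-Methoxy-2-phenylacetic acid with DCC and DMAP should acylate the C5 hydroxyl of both enantiomers and give the (1S,2R,5S,6R) ester F13 and the (1R,2S,5R,6S) ester F14, which are separated by chromatography. F13 is saponified under the conditions of step 13, and the sequence comes back to the route at 19.

**Further compounds**

F1 | step 10 | methyl (E)-4-[9-(benzoyloxymethyl)-8-formyl-3,6,7-trioxatricyclo[3.2.2.0(2,4)]non-8-en-2-yl]-2-methylbut-2-enoate (racemic, peroxide anti to epoxide) | O=CC1=C(COC(=O)c2ccccc2)[C@@H]2OO[C@H]1[C@]3(C/C=C(\C)C(=O)OC)O[C@H]23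
F2 | step 10 | methyl (E)-4-[(1S*,2R*,5S*,6R*)-4-(benzoyloxymethyl)-3-formyl-2,5-dihydroxy-7-oxabicyclo[4.1.0]hept-3-en-1-yl]-2-methylbut-2-enoate (racemic) | O=CC1=C(COC(=O)c2ccccc2)[C@H](O)[C@H]2O[C@@]2(C/C=C(\C)C(=O)OC)[C@@H]1O
F3 | step 10 | 2,5-bis(triethylsilyl) ether of F2 (racemic) | O=CC1=C(COC(=O)c2ccccc2)[C@H](O[Si](CC)(CC)CC)[C@H]2O[C@@]2(C/C=C(\C)C(=O)OC)[C@@H]1O[Si](CC)(CC)CC
F4 | step 10 | 2,5-bis(triethylsilyl) ether of 17 (racemic) | CCCCC/C=C/C1=C(COC(=O)c2ccccc2)[C@H](O[Si](CC)(CC)CC)[C@H]2O[C@@]2(C/C=C(\C)C(=O)OC)[C@@H]1O[Si](CC)(CC)CC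
F5 | step 4 | methyl (E)-4-[3-(diethoxymethyl)-2-formyl-7-oxabicyclo[2.2.1]hepta-2,5-dien-1-yl]-2-methylbut-2-enoate (racemic) | O=CC1=C(C(OCC)OCC)C2C=CC1(C/C=C(\C)C(=O)OC)O2
F6 | step 4 | methyl (E)-4-[5-(diethoxymethyl)-1-formyl-3-oxatetracyclo[3.2.0.0(2,7).0(4,6)]hept-2-yl]-2-methylbut-2-enoate (racemic) | O=CC12C3(C(OCC)OCC)C4OC1(C/C=C(\C)C(=O)OC)C2C34
F7 | step 4 | methyl (E)-4-[5-(diethoxymethyl)-4-formyloxepin-2-yl]-2-methylbut-2-enoate | O=CC1=C(C(OCC)OCC)C=COC(C/C=C(\C)C(=O)OC)=C1
F8 | step 4 | methyl (E)-4-[5-(diethoxymethyl)-4-[(E)-hept-1-enyl]oxepin-2-yl]-2-methylbut-2-enoate | CCCCC/C=C/C1=C(C(OCC)OCC)C=COC(C/C=C(\C)C(=O)OC)=C1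
F9 | step 4 | methyl (E)-4-[9-(diethoxymethyl)-8-[(E)-hept-1-enyl]-3,6,7-trioxatricyclo[3.2.2.0(2,4)]non-8-en-2-yl]-2-methylbut-2-enoate (racemic, peroxide anti to epoxide) | CCCCC/C=C/C1=C(C(OCC)OCC)[C@@H]2OO[C@H]1[C@]3(C/C=C(\C)C(=O)OC)O[C@H]23
F10 | step 4 | methyl (E)-4-[(1S*,2R*,5S*,6R*)-4-(diethoxymethyl)-3-[(E)-hept-1-enyl]-2,5-dihydroxy-7-oxabicyclo[4.1.0]hept-3-en-1-yl]-2-methylbut-2-enoate (racemic) | CCCCC/C=C/C1=C(C(OCC)OCC)[C@H](O)[C@H]2O[C@@]2(C/C=C(\C)C(=O)OC)[C@@H]1O
F11 | step 4 | methyl (E)-4-[(1S*,2R*,5S*,6R*)-4-formyl-3-[(E)-hept-1-enyl]-2,5-dihydroxy-7-oxabicyclo[4.1.0]hept-3-en-1-yl]-2-methylbut-2-enoate (racemic) | CCCCC/C=C/C1=C(C=O)[C@H](O)[C@H]2O[C@@]2(C/C=C(\C)C(=O)OC)[C@@H]1O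
F12 | step 4 | methyl (E)-4-[(1S*,2R*,5S*,6R*)-3-[(E)-hept-1-enyl]-2,5-dihydroxy-4-(hydroxymethyl)-7-oxabicyclo[4.1.0]hept-3-en-1-yl]-2-methylbut-2-enoate (racemic) | CCCCC/C=C/C1=C(CO)[C@H](O)[C@H]2O[C@@]2(C/C=C(\C)C(=O)OC)[C@@H]1O
F13 | step 12 | methyl (E)-4-[(1S,2R,5S,6R)-4-(benzoyloxymethyl)-3-[(E)-hept-1-enyl]-2-hydroxy-5-[(S)-2-methoxy-2-phenylacetoxy]-7-oxabicyclo[4.1.0]hept-3-en-1-yl]-2-methylbut-2-enoate | CCCCC/C=C/C1=C(COC(=O)c2ccccc2)[C@H](OC(=O)[C@@H](OC)c2ccccc2)[C@H]2O[C@@]2(C/C=C(\C)C(=O)OC)[C@@H]1O
F14 | step 12 | methyl (E)-4-[(1R,2S,5R,6S)-4-(benzoyloxymethyl)-3-[(E)-hept-1-enyl]-2-hydroxy-5-[(S)-2-methoxy-2-phenylacetoxy]-7-oxabicyclo[4.1.0]hept-3-en-1-yl]-2-methylbut-2-enoate | CCCCC/C=C/C1=C(COC(=O)c2ccccc2)[C@@H](OC(=O)[C@@H](OC)c2ccccc2)[C@@H]2O[C@]2(C/C=C(\C)C(=O)OC)[C@H]1O
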